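## Analysis of the target

The target 47 is a germacranolide: a ten-membered carbocycle (C1–C10) that is trans-fused across C7–C8 to an α-methylene-γ-butyrolactone (C11–C13, lactone oxygen on C8). The carbocycle holds a conjugated diene, C1=C2–C3=C4, in which both double bonds are cis with respect to the ring (1Z,3E by the sequence rule). C4 carries the acetoxymethyl carbon C15 and C10 the methyl group C14. There are four ring stereocentres (6R,7R,8S,10S). On the C5–C9 zigzag O6, the C7–C11 bond and O8 are all syn, whereas C10 is insulated from this triad by the C9 methylene and must be set independently. A fifth centre is the tertiary carbinol of the (S)-2,3-dihydroxy-2-methylpropanoate on O6. The sensitive groups are the exo-methylene lactone (a Michael acceptor), the primary allylic acetate, a hindered ester next to a free 1,2-diol (acyl migration) and the cis,cis-diene. The difficulty is to close a ten-membered ring while fixing two cis double bonds of one conjugated diene, a geometry that cannot be corrected once the ring exists. The structural feature used here is that C1 and C4, the diene termini, each carry one ring bond (to C10 and to C5) on the same side, and C4 also carries the ester-level carbon C15. This is the diene that a 3-sulfolene bridged from its 2- to its 5-position by C5–C10 releases on loss of sulfur dioxide, and in such a sulfolene the C4–H between sulfone and ester is acidic enough for the C4–C5 bond to be made by alkylation.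

## Retrosynthetic reasoning

**Lactone C12–O8 and the side-chain diol.** The two most fragile groups are made last. Target 47 is traced to its acetonide 46, and 46 is opened at the C12–O8 bond to the diol 43. An allylic primary alcohol on C12 next to a secondary hydroxyl on C8 can be taken to the lactone in one oxidation (through 44 and 45), so the Michael acceptor never meets a base or a hydride. The forward reaction must oxidise only the allylic alcohol and must find O8, not O6, as the lactol partner; O6 is therefore acylated first.

**Ester bond at O6.** 43 is traced through 42 to the alcohol 36 and the acid 40. The cut lies in the acyl–O6 bond, because the acid brings its tertiary stereocentre from the chiral pool (37, through 38 and 39), where only the bromomethyl arm is changed. The esterification has to join two hindered partners and must come after every hydride step.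

**C15 and O6.** 36 goes back through 35 and 34 to the methyl ester 33. C15 is kept at the ester level until the ring is closed because the ester is what makes C4–H acidic; it is then reduced and acetylated. O6 is carried as a 4-methoxybenzyl ether, which survives base, heat and hydride and is removed oxidatively without touching the silyl ethers on O8 and O12.

**The diene.** 33 is traced to the bicycle 32 by adding sulfur dioxide 28 across C1 and C4. No carbon–carbon bond is cut; both double-bond geometries are delegated to one structural element, the bridge. The forward extrusion is concerted and can only turn both bridge bonds inward.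

**C4–C5 (key disconnection).** 32 is opened at C4–C5 to the iodide 31. The cut is made here and not within the diene because C4 is the one carbon of the ring that can be turned into a stabilised carbanion, and C5 is a primary carbon. The forward step must close a ring that is ten-membered through carbon.

**C4–C15, the sulfolene ring and the C5 iodide.** 31 is cut at C4–C15 to the sulfolene 29 and methyl chloroformate 30. 29 is cut at both C–S bonds to the diene 27 and sulfur dioxide 28. The iodide 27 comes from the alcohol 26. The ester is introduced after the cheletropic step because an electron-poor dienoate would not trap 28.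

**C1=C2 and the O5/O6 pair.** 26 arises from 25 by regioselective opening of a 4-methoxybenzylidene acetal, which places the benzyl ether on O6 and frees O5 in one step. 25 is cut at C1=C2 to the aldehyde 23 and the phosphine oxide 24, which supplies C2–C4 with E geometry.

**Protecting-group order and the C12 oxygen.** 23 goes back through 22, 21, 20, 19 and 18 to the diol 17. The acetal 20 is the device that tells O6 from O8; O8 is then silylated. The C12 oxygen is introduced by selenium-mediated allylic oxidation of the 2-propenyl group (17 to 18) at a stage where no carbonyl group lies within reach of the new hydroxyl.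

**C8–C9 and the C8 stereocentre.** 17 comes from the β-hydroxy ketone 15 by 1,3-syn reduction, which relays C6 to C8. 15 is cut at C8–C9 into the Weinreb amide 9 and the alkyllithium 14 made from iodide 13. This is the most convergent cut, and it keeps C10 four bonds away from any new centre.

**C6–C7.** 9 comes from the aldol adduct 8, which is cut at C6–C7 into the imide 6 (from 4 and 5) and the aldehyde 3 (from 1 through 2). One auxiliary-controlled syn aldol sets C6 and C7 and brings in the 2-propenyl branch.

**C10.** The iodide 13 is traced through 12 and 11 to the hydroxy ester 10, whose stereocentre becomes C10 unchanged.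

## Alternatives that were turned down

**Alternative 1: closing the ring at C2–C3 by alkenyl–alkenyl coupling.** The disconnection is the central single bond of the diene. The forward key step would treat the open-chain lactone A2, carrying a Z-alkenyl iodide at C2 and an alkenyl stannane at C3, with Cu(O2CC4H3S) (or Pd2(dba)3 with AsPh3) and so give A1, which is identical with 46 of the present route.
- For it: both geometries are set beforehand by open-chain chemistry, the coupling is neutral and tolerates the complete lactone and both esters, and it lands one step from the target. On precedent for the ring-forming reaction type and on brevity of the endgame it is stronger than the chosen plan.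
- Against it for this target: A2 must carry the methylene lactone, a protodestannylation-prone trisubstituted stannane and a Z-iodide through its whole assembly, and each alkenyl partner needs its own stereoselective synthesis. The bond-forming step must hold two cis-alkenyl termini together in a strained ten-membered metallacycle, where homocoupling and oligomers compete, and it uses stoichiometric copper and tin.
- Comparison: both plans need the same C6–C8 triad. The chosen plan offers one structural element (the bridge) in place of two separately made alkene geometries, and closure at an sp3 carbon by a soft carbanion. Step counts come out about equal, because the two alkenyl fragments cost what the sulfolene steps and the late reduction cost here.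

**Alternative 2: cleaving the ring-fusion alkene of a dihydroaromatic bicycle.** The disconnection reconnects C1 and C6 as a tetrasubstituted alkene. In the forward direction O3 (or epoxidation and H5IO6) would cleave that alkene in the hexahydronaphthalene A4 and open it to the ten-membered dione A3.
- For it: the ring arises by breaking a bond, so no medium-ring closure is needed at all; on this point it is clearly stronger than the chosen plan. The cis C3=C4 bond is inherited from a six-membered ring, and the starting materials are cheap aromatics.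
- Against it: A3 has ketones where the target has an alkene carbon (C1) and an acylated carbinol (C6). Turning the C1 ketone into a cis C1=C2 bond conjugated with C3=C4 requires regioselective enolisation away from C10, which is α to that ketone and would epimerise. The C6 ketone must be reduced under transannular control, the 1,6-dione is set up for transannular aldol reaction, C13 is still missing, and the cleavage must spare the trisubstituted C3=C4 bond.
- Comparison: the ring comes easily but the functional groups come late, in many steps. The chosen plan gives up the easy ring formation but delivers the diene complete, with C15 at the ester level, one step after ring closure, and sets C6, C7 and C8 in an open chain.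

**Alternative 3: ring contraction by [2,3]-Wittig rearrangement.** The disconnection is C6–C7. In the forward step n-BuLi would exchange tin for lithium at C6 of the thirteen-membered α-stannyl allyl ether A6, and the [2,3]-shift would form C6–C7 and the C11=C13 methylene, contracting the ring to the ten-membered alcohol A5.
- For it: a thirteen-membered ether is easier to close than any ten-membered ring, and one step makes a carbon–carbon bond, the exo-methylene unit and two stereocentres. On ring size and on bond economy in the key step it is stronger.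
- Against it: the cis,cis-diene must already be present in A6, so the central geometric problem is only moved to an earlier stage. The C6/C7 relation and its relation to C8 depend on the fold of a thirteen-membered transition state, which cannot be predicted with confidence. The α-alkoxy carbanion sits next to the C5 hydrogens, which are allylic to the diene (proton transfer, [1,2]-shift). The C6 stannane must be made in defined configuration.
- Comparison: the chosen plan sets C6, C7 and C8 by an aldol reaction and a directed reduction of predictable outcome and uses the ring-forming event itself to create the diene.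

Key step: step 22

Remarks on the chemistry:
- Positions are numbered C1–C15 as in the analysis.
- The cheletropic addition of step 20 is not expected to control C1. Compounds 29, 31 and 32 are therefore carried as C1 epimers (the 1R epimer is written), which converge in step 23.
- C4 of 31 is left open because it equilibrates through the carbanion.
- The acetal carbon of 20–25 forms as both epimers, without consequence.
- Anions formed by simple deprotonation are counted as forms of the numbered compound.

## Route

Step 1
Reactants: 1 2,2-diethoxyethanol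
Product: 2 1-[(2,2-diethoxyethoxy)methyl]-4-methoxybenzene
Conditions: NaH, 4-methoxybenzyl chloride, Bu4NI (cat.), THF, 0 °C → rt
Reagents that add atoms: 4-methoxybenzyl chloride, COc1ccc(CCl)cc1
Why: Williamson ether synthesis; the sodium alkoxide of 1 displaces the benzylic chloride by SN2 under iodide catalysis, and the acetal is inert to base.

Step 2
Reactants: 2 1-[(2,2-diethoxyethoxy)methyl]-4-methoxybenzene
Product: 3 2-[(4-methoxybenzyl)oxy]acetaldehyde
Conditions: 1 M HCl, THF, rt
Reagents that add atoms: water, O
Why: Acid-catalysed acetal hydrolysis; the 4-methoxybenzyl ether survives dilute aqueous acid at room temperature, and 3 is used without storage because α-alkoxy aldehydes hydrate and oligomerise.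

Step 3
Reactants: 4 (S)-4-benzyloxazolidin-2-one; 5 3-methylbut-2-enoyl chloride
Product: 6 (S)-4-benzyl-3-(3-methylbut-2-enoyl)oxazolidin-2-one
Conditions: n-BuLi, THF, −78 °C; then 5, −78 → 0 °C
Reagents that add atoms: none
Why: N-acylation of the lithiated oxazolidinone by the acid chloride, the standard preparation of Evans imides.

Step 4
Reactants: 6 (S)-4-benzyl-3-(3-methylbut-2-enoyl)oxazolidin-2-one; 3 2-[(4-methoxybenzyl)oxy]acetaldehyde
Product: 8 (S)-4-benzyl-3-[(2S,3S)-3-hydroxy-4-[(4-methoxybenzyl)oxy]-2-(prop-1-en-2-yl)butanoyl]oxazolidin-2-one, via dibutylboron dienolate 7 (not isolated)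
Conditions: Bu2BOTf, Et3N, CH2Cl2, −78 → 0 °C; then 3, −78 → 0 °C; pH 7 buffer, MeOH, H2O2, 0 °C
Reagents that add atoms: none
Why: Evans syn-aldol reaction of a vinylogously enolised (crotonate-type) imide: γ-deprotonation gives the Z(O) dienol borinate 7, which reacts at its α-carbon through a chair Zimmerman–Traxler transition state. The (S)-benzyl auxiliary shields one enolate face and so sets C7 (S) and C6 (S), that is the syn relation of the C7–C11 bond and O6, and it installs the 2-propenyl branch.

Step 5
Reactants: 8 (S)-4-benzyl-3-[(2S,3S)-3-hydroxy-4-[(4-methoxybenzyl)oxy]-2-(prop-1-en-2-yl)butanoyl]oxazolidin-2-one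
Product: 9 (2S,3S)-3-hydroxy-N-methoxy-4-[(4-methoxybenzyl)oxy]-N-methyl-2-(prop-1-en-2-yl)butanamide
Conditions: MeNH(OMe)·HCl, AlMe3, CH2Cl2, −15 → 0 °C
Reagents that add atoms: N,O-dimethylhydroxylamine hydrochloride, CNOC.Cl
Why: Aluminium-amide transamidation of the β-hydroxy imide to the Weinreb amide, assisted by the free C6 hydroxyl; the non-basic conditions leave the α-stereocentre C7 and the β,γ-double bond in place and return auxiliary 4.

Step 6
Reactants: 10 methyl (R)-3-hydroxy-2-methylpropanoate
Product: 11 methyl (R)-3-[(tert-butyldimethylsilyl)oxy]-2-methylpropanoate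
Conditions: TBSCl, imidazole, CH2Cl2, rt
Reagents that add atoms: tert-butyldimethylsilyl chloride, CC(C)(C)[Si](C)(C)Cl
Why: Silylation of the primary alcohol; the stereocentre that becomes C10 comes from the chiral pool and is not touched.

Step 7
Reactants: 11 methyl (R)-3-[(tert-butyldimethylsilyl)oxy]-2-methylpropanoate
Product: 12 (S)-3-[(tert-butyldimethylsilyl)oxy]-2-methylpropan-1-ol
Conditions: i-Bu2AlH, CH2Cl2, −78 → 0 °C
Reagents that add atoms: none
Why: Hydride reduction of the ester to the primary alcohol; no base able to epimerise the α-centre is present.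

Step 8
Reactants: 12 (S)-3-[(tert-butyldimethylsilyl)oxy]-2-methylpropan-1-ol
Product: 13 (R)-tert-butyl(3-iodo-2-methylpropoxy)dimethylsilane
Conditions: I2, PPh3, imidazole, CH2Cl2, 0 °C → rt
Reagents that add atoms: iodine, II
Why: Appel-type iodination through the alkoxyphosphonium salt; the SN2 step at the primary carbon does not involve the stereocentre.

Step 9
Reactants: 13 (R)-tert-butyl(3-iodo-2-methylpropoxy)dimethylsilane; 9 (2S,3S)-3-hydroxy-N-methoxy-4-[(4-methoxybenzyl)oxy]-N-methyl-2-(prop-1-en-2-yl)butanamide
Product: 15 (2S,3S,6S)-7-[(tert-butyldimethylsilyl)oxy]-2-hydroxy-1-[(4-methoxybenzyl)oxy]-6-methyl-3-(prop-1-en-2-yl)heptan-4-one, via alkyllithium 14 (not isolated)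
Conditions: 13, t-BuLi (2 equiv), Et2O, −78 °C; then 9 (pretreated with i-PrMgCl, THF, −78 °C), −78 → −30 °C; aq. NH4Cl
Reagents that add atoms: none
Why: Iodine–lithium exchange followed by acyl substitution at the Weinreb amide, whose chelated tetrahedral adduct prevents over-addition; the C6 hydroxyl is masked as its magnesium alkoxide. Addition at −78 °C is expected to outrun deprotonation at C7, and 15 is reduced without delay because its C7–H is both α to the ketone and allylic.

Step 10
Reactants: 15 (2S,3S,6S)-7-[(tert-butyldimethylsilyl)oxy]-2-hydroxy-1-[(4-methoxybenzyl)oxy]-6-methyl-3-(prop-1-en-2-yl)heptan-4-one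
Product: 17 (2S,3R,4S,6S)-7-[(tert-butyldimethylsilyl)oxy]-1-[(4-methoxybenzyl)oxy]-6-methyl-3-(prop-1-en-2-yl)heptane-2,4-diol, via boron chelate 16 (not isolated)
Conditions: Et2BOMe, THF/MeOH (4:1), −78 °C; NaBH4; AcOH, then MeOH co-evaporation
Reagents that add atoms: none
Why: Narasaka–Prasad reduction: the six-membered boron chelate 16 of the β-hydroxy ketone takes hydride by external axial attack, which gives the 1,3-syn diol and so sets C8 (S) from C6. With the syn-aldol substituent on C7 this completes the all-syn C6–C7–C8 triad.

Step 11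
Reactants: 17 (2S,3R,4S,6S)-7-[(tert-butyldimethylsilyl)oxy]-1-[(4-methoxybenzyl)oxy]-6-methyl-3-(prop-1-en-2-yl)heptane-2,4-diol
Product: 18 (2S,3R,4S,6S)-7-[(tert-butyldimethylsilyl)oxy]-3-(3-hydroxyprop-1-en-2-yl)-1-[(4-methoxybenzyl)oxy]-6-methylheptane-2,4-diol
Conditions: SeO2 (0.5 equiv), t-BuOOH, CH2Cl2, 0 °C → rt
Reagents that add atoms: tert-butyl hydroperoxide, CC(C)(C)OO
Why: Allylic oxidation by SeO2 (ene reaction, then [2,3]-sigmatropic shift, with t-BuOOH as reoxidant) converts the methyl group of the 1,1-disubstituted alkene into CH2OH and returns the double bond to C11=C13. The C7–H is not expected to react because allylic strain holds it in the plane of the alkene and its carbon is flanked by two oxygenated centres.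

Step 12
Reactants: 18 (2S,3R,4S,6S)-7-[(tert-butyldimethylsilyl)oxy]-3-(3-hydroxyprop-1-en-2-yl)-1-[(4-methoxybenzyl)oxy]-6-methylheptane-2,4-diol
Product: 19 (2S,3R,4S,6S)-7-[(tert-butyldimethylsilyl)oxy]-3-{3-[(tert-butyldiphenylsilyl)oxy]prop-1-en-2-yl}-1-[(4-methoxybenzyl)oxy]-6-methylheptane-2,4-diol
Conditions: TBDPSCl, imidazole, CH2Cl2, 0 °C
Reagents that add atoms: tert-butyldiphenylsilyl chloride, CC(C)(C)[Si](Cl)(c1ccccc1)c1ccccc1
Why: Selective silylation of the primary allylic hydroxyl in the presence of two hindered secondary ones; the diphenylsilyl group is chosen so that the C1 silyl ether can later be removed beside it.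

Step 13
Reactants: 19 (2S,3R,4S,6S)-7-[(tert-butyldimethylsilyl)oxy]-3-{3-[(tert-butyldiphenylsilyl)oxy]prop-1-en-2-yl}-1-[(4-methoxybenzyl)oxy]-6-methylheptane-2,4-diol
Product: 20 O5,O6-(4-methoxybenzylidene) acetal of 19 (1,3-dioxolane; C8 hydroxyl free)
Conditions: DDQ, 4 Å molecular sieves, CH2Cl2, 0 °C
Reagents that add atoms: none
Why: Anhydrous oxidation of the 4-methoxybenzyl ether gives an oxocarbenium ion that is trapped by the neighbouring C6 hydroxyl as the five-membered acetal; the seven-membered alternative through O8 does not compete. This ties up O5 and O6 and leaves O8 as the only free hydroxyl.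

Step 14
Reactants: 20 O5,O6-(4-methoxybenzylidene) acetal of 19 (1,3-dioxolane; C8 hydroxyl free)
Product: 21 C8 tert-butyldimethylsilyl ether of 20
Conditions: TBSOTf, 2,6-lutidine, CH2Cl2, −78 °C
Reagents that add atoms: tert-butyldimethylsilyl trifluoromethanesulfonate, CC(C)(C)[Si](C)(C)OS(=O)(=O)C(F)(F)F
Why: Silylation of the hindered secondary C8 hydroxyl with the silyl triflate; the buffered low-temperature conditions keep the acetal intact.

Step 15
Reactants: 21 C8 tert-butyldimethylsilyl ether of 20
Product: 22 C1 primary alcohol from 21 (O8 TBS; O12 TBDPS; O5,O6 acetal)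
Conditions: HF·pyridine, pyridine, THF, 0 °C → rt
Reagents that add atoms: none
Why: Selective desilylation: buffered HF cleaves the unhindered primary TBS ether on C1 much faster than the hindered secondary TBS ether on C8 or the primary TBDPS ether on C12.

Step 16
Reactants: 22 C1 primary alcohol from 21 (O8 TBS; O12 TBDPS; O5,O6 acetal)
Product: 23 C1 aldehyde from 22
Conditions: Dess–Martin periodinane, NaHCO3, CH2Cl2, 0 °C → rt
Reagents that add atoms: none
Why: Dess–Martin oxidation under buffered neutral conditions, chosen to avoid epimerisation of the α-stereocentre C10; 23 is used at once.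

Step 17
Reactants: 23 C1 aldehyde from 22; 24 allyl(diphenyl)phosphine oxide
Product: 25 (1E)-C1=C2–C3=C4 terminal diene from 23 (O5,O6 acetal retained)
Conditions: 24, n-BuLi, THF/HMPA, −78 °C; then 23, −78 °C → rt
Reagents that add atoms: none
Why: Horner–Wittig olefination: the lithiated allylphosphine oxide adds through its α-carbon in the presence of HMPA, and syn-elimination of diphenylphosphinate gives the E-configured terminal 1,3-diene, the geometry that reaches the s-cis form needed in step 20.

Step 18
Reactants: 25 (1E)-C1=C2–C3=C4 terminal diene from 23 (O5,O6 acetal retained)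
Product: 26 C5 primary alcohol with 4-methoxybenzyl ether on O6 (diene; O8 TBS; O12 TBDPS)
Conditions: i-Bu2AlH, CH2Cl2, −78 → 0 °C
Reagents that add atoms: none
Why: Reductive opening of the 4-methoxybenzylidene acetal: aluminium coordinates the less hindered primary oxygen O5, the C–O5 bond breaks and hydride reduces the oxocarbenium ion. This leaves the 4-methoxybenzyl ether on the secondary O6 and frees the C5 hydroxyl.

Step 19
Reactants: 26 C5 primary alcohol with 4-methoxybenzyl ether on O6 (diene; O8 TBS; O12 TBDPS)
Product: 27 C5 iodide from 26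
Conditions: I2, PPh3, imidazole, CH2Cl2, 0 °C
Reagents that add atoms: iodine, II
Why: Appel-type iodination of the primary alcohol; PPh3 is kept in slight excess so that no free iodine meets the diene.

Step 20
Reactants: 27 C5 iodide from 26; 28 sulfur dioxide
Product: 29 2-substituted 3-sulfolene from 27 (2,5-dihydrothiophene 1,1-dioxide attached through C1 to C10; 1R epimer written)
Conditions: 28 (liquid, excess), hydroquinone (cat.), NaHCO3 (solid), CH2Cl2, sealed tube, rt → 40 °C
Reagents that add atoms: none
Why: Cheletropic [4+1] addition of sulfur dioxide to the s-cis conformer of the E-diene gives the 3-sulfolene; the isolated 1,1-disubstituted alkene, the iodide and the ethers do not react. The new centre C1 forms without control as both epimers, which is accepted because it disappears in step 23.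

Step 21
Reactants: 29 2-substituted 3-sulfolene from 27 (2,5-dihydrothiophene 1,1-dioxide attached through C1 to C10; 1R epimer written); 30 methyl chloroformate
Product: 31 methyl 5-substituted 2,5-dihydrothiophene-2-carboxylate 1,1-dioxide with C5 iodide (cyclisation precursor; 1R epimer written; both C4 epimers)
Conditions: 30 (1.5 equiv), then LiN(SiMe3)2 (2.2 equiv) added slowly, THF, −78 °C; AcOH, −78 °C
Reagents that add atoms: none
Why: Acylation of an α-sulfonyl carbanion under in situ trapping: the amide base removes a proton from the unsubstituted C4 methylene (C1 is tertiary and shielded), and the carbanion is C-acylated by the chloroformate before it can open to a dienyl sulfinate. Acylation is far faster at −78 °C than attack on the β-branched C5 iodide, and the second equivalent of base stores 31 as its stabilised anion until the cold quench.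

Step 22
Reactants: 31 methyl 5-substituted 2,5-dihydrothiophene-2-carboxylate 1,1-dioxide with C5 iodide (cyclisation precursor; 1R epimer written; both C4 epimers)
Product: 32 methyl 11-thiabicyclo[6.2.1]undec-9-ene-carboxylate 11,11-dioxide holding the ten-membered carbocycle (SO2 bridge between C1 and C4; ester on C4)
Conditions: Cs2CO3, DMF, syringe-pump addition of 31 to about 1 mM, 25 → 40 °C
Reagents that add atoms: none
Why: Proposed new method: Cs2CO3 removes the C4 proton, which is flanked by the sulfone, the ester and the C2=C3 double bond, and the soft carbanion displaces the primary C5 iodide by SN2, forming C4–C5; the closest known reaction type is the intermolecular α-alkylation of 2-alkoxycarbonyl-3-sulfolenes with primary halides under carbonate bases, here asked to work within one molecule across a six-atom tether. The ten-membered carbocycle closes in a 10-exo-tet mode (9-exo-tet if the ring is counted through sulfur) and arises as an 11-thiabicyclo[6.2.1]undec-9-ene 11,11-dioxide. The new quaternary stereocentre C4 is set by C1: the tether C5–C10 is anchored at C1 and can reach the planar C4 carbanion only on the face of the five-membered ring on which it already lies, so only the cis-bridged bicycle can form and each C1 epimer of 31 gives a single C4 configuration. The C4 epimers of 31 interconvert through the carbanion, so both feed the closure. The step needs alkylation at C4 and not at C2 or on the enolate oxygen; the charge is concentrated at C4 between the two acceptors, whereas attack through C2 would give an eight-membered ring fused to a 2-sulfolene and is the main competitor. It also needs ring closure to beat dimerisation, which slow addition to about 1 mM and the large, weakly coordinating caesium ion are meant to secure. The temperature is kept at or below 40 °C so that neither 31 nor 32 loses sulfur dioxide before the bridge is closed, and the carbonate is too weak to touch C1–H, the silyl ethers or the 4-methoxybenzyl ether.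

Step 23
Reactants: 32 methyl 11-thiabicyclo[6.2.1]undec-9-ene-carboxylate 11,11-dioxide holding the ten-membered carbocycle (SO2 bridge between C1 and C4; ester on C4)
Product: 33 ring-cis,cis dienoate: methyl (1Z,3E)-cyclodeca-1,3-diene-4-carboxylate core (O6 PMB; O8 TBS; O12 TBDPS)
Conditions: toluene, pyridine (cat.), 110 °C
Reagents that add atoms: none
Why: Retro-cheletropic loss of sulfur dioxide, a concerted disrotatory process: C5 and C10 are held on one face by the bridge and must both turn inward, so only the ring-cis,cis diene with the ester on C4 can form. C1 becomes trigonal, so both C1 epimers of 32 give the same 33.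

Step 24
Reactants: 33 ring-cis,cis dienoate: methyl (1Z,3E)-cyclodeca-1,3-diene-4-carboxylate core (O6 PMB; O8 TBS; O12 TBDPS)
Product: 34 C15 allylic alcohol from 33
Conditions: i-Bu2AlH, CH2Cl2, −78 °C
Reagents that add atoms: none
Why: 1,2-Reduction of the dienoate to the primary allylic alcohol at low temperature; ethers, silyl groups and the diene are unaffected.

Step 25
Reactants: 34 C15 allylic alcohol from 33
Product: 35 C15 acetate of 34
Conditions: Ac2O, pyridine, DMAP (cat.), CH2Cl2, 0 °C → rt
Reagents that add atoms: acetic anhydride, CC(=O)OC(C)=O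
Why: Acylation of the only free hydroxyl installs the acetate of the target.

Step 26
Reactants: 35 C15 acetate of 34
Product: 36 C6 alcohol from 35
Conditions: DDQ, CH2Cl2/pH 7 buffer (10:1), 0 °C
Reagents that add atoms: none
Why: Oxidative cleavage of the 4-methoxybenzyl ether by DDQ (hydride abstraction, then hydrolysis of the oxocarbenium ion) frees the C6 hydroxyl; buffered wet CH2Cl2 at 0 °C keeps the exposure of the diene short.

Step 27
Reactants: 37 (R)-3-bromo-2-hydroxy-2-methylpropanoic acid
Product: 39 (S)-2,3-dihydroxy-2-methylpropanoic acid, via sodium glycidate 38 (not isolated)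
Conditions: 2 M NaOH (aq.), 0 → 80 °C; then H+ ion-exchange resin
Reagents that add atoms: sodium hydroxide, [Na+].[OH-]
Why: Intramolecular Williamson closure of the bromohydrin to the glycidate 38, then SN2 opening by hydroxide at the unhindered CH2. The bond from the tertiary carbon to oxygen is never broken, so the centre is retained; the descriptor changes from R to S only because CH2OH ranks below CO2H.

Step 28
Reactants: 39 (S)-2,3-dihydroxy-2-methylpropanoic acid
Product: 40 (S)-2,2,4-trimethyl-1,3-dioxolane-4-carboxylic acid
Conditions: 2-methoxypropene, PPTS (cat.), DMF, 0 °C → rt; aqueous work-up at pH 3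
Reagents that add atoms: 2-methoxypropene, C=C(C)OC
Why: Acid-catalysed ketalisation of the 1,2-diol under kinetic conditions; any labile mixed ketal ester at the carboxyl group is hydrolysed in the work-up.

Step 29
Reactants: 40 (S)-2,2,4-trimethyl-1,3-dioxolane-4-carboxylic acid; 36 C6 alcohol from 35
Product: 42 C6 ester of 36 with acid 40, via mixed anhydride 41 (not isolated)
Conditions: 40, 2,4,6-Cl3C6H2COCl, Et3N, toluene, rt; then 36, DMAP, toluene, rt → 40 °C
Reagents that add atoms: none
Why: Yamaguchi esterification: DMAP attacks the mixed anhydride 41 at the aliphatic carbonyl, and the acylpyridinium ion acylates the hindered C6 hydroxyl. Neither partner has an epimerisable centre next to the reacting carbonyl.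

Step 30
Reactants: 42 C6 ester of 36 with acid 40
Product: 43 C8,C12 diol from 42
Conditions: HF·pyridine, pyridine, THF, 0 °C → rt
Reagents that add atoms: none
Why: Fluoride-mediated cleavage of both silyl ethers under buffered, weakly acidic conditions, which avoid a base-induced acyl shift from O6 to O8 and leave the acetonide, the acetate and the diene untouched.

Step 31
Reactants: 43 C8,C12 diol from 42
Product: 46 acetonide of the target (8,12-lactone closed), via hydroxy enal 44 (not isolated), via lactol 45 (not isolated)
Conditions: MnO2 (activated, excess), CH2Cl2, rt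
Reagents that add atoms: none
Why: MnO2 oxidises only the allylic primary alcohol to the enal 44, which closes with the C8 hydroxyl to the lactol 45; the lactol is oxidised further to the α-methylene-γ-butyrolactone (oxidative lactonisation of a 2-methylene-1,4-diol). O6 is already acylated, so only the 8,12-lactone, with the trans fusion fixed by C7 and C8, can form.

Step 32
Reactants: 46 acetonide of the target (8,12-lactone closed)
Product: 47 CNP0347302.1 (target)
Conditions: AcOH/H2O (4:1), 40 °C
Reagents that add atoms: none
Why: Acid-catalysed acetonide hydrolysis frees the 1,2-diol; aqueous acetic acid is too mild to ionise the allylic acetate or to add to the methylene lactone.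

## Compound list

1 | 2,2-diethoxyethanol | CCOC(CO)OCC | starting material
2 | 1-[(2,2-diethoxyethoxy)methyl]-4-methoxybenzene | CCOC(COCc1ccc(OC)cc1)OCC | intermediate
3 | 2-[(4-methoxybenzyl)oxy]acetaldehyde | COc1ccc(COCC=O)cc1 | intermediate
4 | (S)-4-benzyloxazolidin-2-one | O=C1OC[C@H](Cc2ccccc2)N1 | starting material
5 | 3-methylbut-2-enoyl chloride | CC(C)=CC(=O)Cl | starting material
6 | (S)-4-benzyl-3-(3-methylbut-2-enoyl)oxazolidin-2-one | CC(C)=CC(=O)N1[C@@H](Cc2ccccc2)COC1=O | intermediate
7 | dibutylboron (Z)-dienolate of 6 | C=C(C)/C=C(\OB(CCCC)CCCC)N1[C@@H](Cc2ccccc2)COC1=O | intermediate (not isolated)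
8 | (S)-4-benzyl-3-[(2S,3S)-3-hydroxy-4-[(4-methoxybenzyl)oxy]-2-(prop-1-en-2-yl)butanoyl]oxazolidin-2-one | COc1ccc(COC[C@@H](O)[C@H](C(C)=C)C(=O)N2[C@@H](Cc3ccccc3)COC2=O)cc1 | intermediate
9 | (2S,3S)-3-hydroxy-N-methoxy-4-[(4-methoxybenzyl)oxy]-N-methyl-2-(prop-1-en-2-yl)butanamide | COc1ccc(COC[C@@H](O)[C@H](C(C)=C)C(=O)N(C)OC)cc1 | intermediate
10 | methyl (R)-3-hydroxy-2-methylpropanoate | COC(=O)[C@H](C)CO | starting material
11 | methyl (R)-3-[(tert-butyldimethylsilyl)oxy]-2-methylpropanoate | COC(=O)[C@H](C)CO[Si](C)(C)C(C)(C)C | intermediate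
12 | (S)-3-[(tert-butyldimethylsilyl)oxy]-2-methylpropan-1-ol | OC[C@H](C)CO[Si](C)(C)C(C)(C)C | intermediate
13 | (R)-tert-butyl(3-iodo-2-methylpropoxy)dimethylsilane | IC[C@H](C)CO[Si](C)(C)C(C)(C)C | intermediate
14 | (S)-{3-[(tert-butyldimethylsilyl)oxy]-2-methylpropyl}lithium | [Li]C[C@H](C)CO[Si](C)(C)C(C)(C)C | intermediate (not isolated)
15 | (2S,3S,6S)-7-[(tert-butyldimethylsilyl)oxy]-2-hydroxy-1-[(4-methoxybenzyl)oxy]-6-methyl-3-(prop-1-en-2-yl)heptan-4-one | COc1ccc(COC[C@@H](O)[C@H](C(C)=C)C(=O)C[C@H](C)CO[Si](C)(C)C(C)(C)C)cc1 | intermediate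
16 | diethylboron chelate (O-diethylborinate) of 15 | COc1ccc(COC[C@@H](OB(CC)CC)[C@H](C(C)=C)C(=O)C[C@H](C)CO[Si](C)(C)C(C)(C)C)cc1 | intermediate (not isolated)
17 | (2S,3R,4S,6S)-7-[(tert-butyldimethylsilyl)oxy]-1-[(4-methoxybenzyl)oxy]-6-methyl-3-(prop-1-en-2-yl)heptane-2,4-diol | COc1ccc(COC[C@@H](O)[C@H](C(C)=C)[C@@H](O)C[C@H](C)CO[Si](C)(C)C(C)(C)C)cc1 | intermediate
18 | (2S,3R,4S,6S)-7-[(tert-butyldimethylsilyl)oxy]-3-(3-hydroxyprop-1-en-2-yl)-1-[(4-methoxybenzyl)oxy]-6-methylheptane-2,4-diol | COc1ccc(COC[C@@H](O)[C@H](C(=C)CO)[C@@H](O)C[C@H](C)CO[Si](C)(C)C(C)(C)C)cc1 | intermediate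
19 | (2S,3R,4S,6S)-7-[(tert-butyldimethylsilyl)oxy]-3-{3-[(tert-butyldiphenylsilyl)oxy]prop-1-en-2-yl}-1-[(4-methoxybenzyl)oxy]-6-methylheptane-2,4-diol | COc1ccc(COC[C@@H](O)[C@H](C(=C)CO[Si](c2ccccc2)(c2ccccc2)C(C)(C)C)[C@@H](O)C[C@H](C)CO[Si](C)(C)C(C)(C)C)cc1 | intermediate
20 | O5,O6-(4-methoxybenzylidene) acetal of 19 (1,3-dioxolane, both acetal epimers; C8 hydroxyl free; C6, C7, C8, C10 as in 19) | COc1ccc(C2OC[C@@H](O2)[C@H](C(=C)CO[Si](c3ccccc3)(c3ccccc3)C(C)(C)C)[C@@H](O)C[C@H](C)CO[Si](C)(C)C(C)(C)C)cc1 | intermediate
21 | C8 tert-butyldimethylsilyl ether of 20 | COc1ccc(C2OC[C@@H](O2)[C@H](C(=C)CO[Si](c3ccccc3)(c3ccccc3)C(C)(C)C)[C@@H](O[Si](C)(C)C(C)(C)C)C[C@H](C)CO[Si](C)(C)C(C)(C)C)cc1 | intermediate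
22 | C1 primary alcohol from 21 (O8 TBS; O12 TBDPS; O5,O6 acetal) | COc1ccc(C2OC[C@@H](O2)[C@H](C(=C)CO[Si](c3ccccc3)(c3ccccc3)C(C)(C)C)[C@@H](O[Si](C)(C)C(C)(C)C)C[C@H](C)CO)cc1 | intermediate
23 | C1 aldehyde from 22 | COc1ccc(C2OC[C@@H](O2)[C@H](C(=C)CO[Si](c3ccccc3)(c3ccccc3)C(C)(C)C)[C@@H](O[Si](C)(C)C(C)(C)C)C[C@H](C)C=O)cc1 | intermediate
24 | allyl(diphenyl)phosphine oxide | C=CCP(=O)(c1ccccc1)c1ccccc1 | starting material
25 | (1E)-C1=C2–C3=C4 terminal diene from 23 (O5,O6 acetal retained) | COc1ccc(C2OC[C@@H](O2)[C@H](C(=C)CO[Si](c3ccccc3)(c3ccccc3)C(C)(C)C)[C@@H](O[Si](C)(C)C(C)(C)C)C[C@H](C)/C=C/C=C)cc1 | intermediate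
26 | C5 primary alcohol with 4-methoxybenzyl ether on O6 (E-diene; O8 TBS; O12 TBDPS) | OC[C@@H](OCc1ccc(OC)cc1)[C@H](C(=C)CO[Si](c1ccccc1)(c1ccccc1)C(C)(C)C)[C@@H](O[Si](C)(C)C(C)(C)C)C[C@H](C)/C=C/C=C | intermediate
27 | C5 iodide from 26 | IC[C@@H](OCc1ccc(OC)cc1)[C@H](C(=C)CO[Si](c1ccccc1)(c1ccccc1)C(C)(C)C)[C@@H](O[Si](C)(C)C(C)(C)C)C[C@H](C)/C=C/C=C | intermediate
28 | sulfur dioxide | O=S=O | starting material
29 | 2-substituted 3-sulfolene from 27 (2,5-dihydrothiophene 1,1-dioxide attached through C1 to C10; 1R epimer written) | IC[C@@H](OCc1ccc(OC)cc1)[C@H](C(=C)CO[Si](c1ccccc1)(c1ccccc1)C(C)(C)C)[C@@H](O[Si](C)(C)C(C)(C)C)C[C@H](C)[C@@H]1C=CCS1(=O)=O | intermediate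
30 | methyl chloroformate | COC(=O)Cl | starting material
31 | methyl 5-substituted 2,5-dihydrothiophene-2-carboxylate 1,1-dioxide with C5 iodide (cyclisation precursor; 1R epimer written; both C4 epimers) | IC[C@@H](OCc1ccc(OC)cc1)[C@H](C(=C)CO[Si](c1ccccc1)(c1ccccc1)C(C)(C)C)[C@@H](O[Si](C)(C)C(C)(C)C)C[C@H](C)[C@@H]1C=CC(C(=O)OC)S1(=O)=O | intermediate
32 | methyl 11-thiabicyclo[6.2.1]undec-9-ene-carboxylate 11,11-dioxide holding the ten-membered carbocycle (SO2 bridge between C1 and C4; ester on C4; O6 PMB; O8 TBS; O12 TBDPS) | O=S1(=O)[C@H]2C=C[C@]1(C(=O)OC)C[C@@H](OCc3ccc(OC)cc3)[C@H](C(=C)CO[Si](c3ccccc3)(c3ccccc3)C(C)(C)C)[C@@H](O[Si](C)(C)C(C)(C)C)C[C@@H]2C | intermediate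
33 | ring-cis,cis dienoate: methyl (1Z,3E)-cyclodeca-1,3-diene-4-carboxylate core (O6 PMB; O8 TBS; O12 TBDPS) | C[C@@H]1/C=C\C=C(\C(=O)OC)C[C@@H](OCc2ccc(OC)cc2)[C@H](C(=C)CO[Si](c2ccccc2)(c2ccccc2)C(C)(C)C)[C@@H](O[Si](C)(C)C(C)(C)C)C1 | intermediate
34 | C15 allylic alcohol from 33 | C[C@@H]1/C=C\C=C(\CO)C[C@@H](OCc2ccc(OC)cc2)[C@H](C(=C)CO[Si](c2ccccc2)(c2ccccc2)C(C)(C)C)[C@@H](O[Si](C)(C)C(C)(C)C)C1 | intermediate
35 | C15 acetate of 34 | C[C@@H]1/C=C\C=C(\COC(C)=O)C[C@@H](OCc2ccc(OC)cc2)[C@H](C(=C)CO[Si](c2ccccc2)(c2ccccc2)C(C)(C)C)[C@@H](O[Si](C)(C)C(C)(C)C)C1 | intermediate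
36 | C6 alcohol from 35 | C[C@@H]1/C=C\C=C(\COC(C)=O)C[C@@H](O)[C@H](C(=C)CO[Si](c2ccccc2)(c2ccccc2)C(C)(C)C)[C@@H](O[Si](C)(C)C(C)(C)C)C1 | intermediate
37 | (R)-3-bromo-2-hydroxy-2-methylpropanoic acid | OC(=O)[C@@](C)(O)CBr | starting material
38 | sodium (S)-2-methyloxirane-2-carboxylate | [Na+].[O-]C(=O)[C@@]1(C)OC1 | intermediate (not isolated)
39 | (S)-2,3-dihydroxy-2-methylpropanoic acid | OC(=O)[C@@](C)(O)CO | intermediate
40 | (S)-2,2,4-trimethyl-1,3-dioxolane-4-carboxylic acid | OC(=O)[C@@]1(C)OC(C)(C)OC1 | intermediate
41 | mixed anhydride of 40 with 2,4,6-trichlorobenzoic acid | O=C(OC(=O)[C@@]1(C)OC(C)(C)OC1)c1c(Cl)cc(Cl)cc1Cl | intermediate (not isolated)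
42 | C6 ester of 36 with acid 40 (O8 TBS; O12 TBDPS) | C[C@@H]1/C=C\C=C(\COC(C)=O)C[C@@H](OC(=O)[C@@]2(C)OC(C)(C)OC2)[C@H](C(=C)CO[Si](c2ccccc2)(c2ccccc2)C(C)(C)C)[C@@H](O[Si](C)(C)C(C)(C)C)C1 | intermediate
43 | C8,C12 diol from 42 | C[C@@H]1/C=C\C=C(\COC(C)=O)C[C@@H](OC(=O)[C@@]2(C)OC(C)(C)OC2)[C@H](C(=C)CO)[C@@H](O)C1 | intermediate
44 | C12 enal with free C8 hydroxyl | C[C@@H]1/C=C\C=C(\COC(C)=O)C[C@@H](OC(=O)[C@@]2(C)OC(C)(C)OC2)[C@H](C(=C)C=O)[C@@H](O)C1 | intermediate (not isolated)
45 | C12 lactol (O8–C12 closed; both C12 epimers) | C=C1C(O)O[C@H]2C[C@H](C)/C=C\C=C(\COC(C)=O)C[C@@H](OC(=O)[C@@]3(C)OC(C)(C)OC3)[C@H]12 | intermediate (not isolated)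
46 | acetonide of the target (8,12-lactone closed) | C=C1C(=O)O[C@H]2C[C@H](C)/C=C\C=C(\COC(C)=O)C[C@@H](OC(=O)[C@@]3(C)OC(C)(C)OC3)[C@H]12 | intermediate
47 | CNP0347302.1: (6R,7R,8S,10S)-germacra-1Z,3E,11(13)-trien-8,12-olide with 15-acetoxy and 6-O-[(S)-2,3-dihydroxy-2-methylpropanoyl] groups | C=C1C(=O)O[C@H]2C[C@H](C)/C=C\C=C(\COC(C)=O)C[C@@H](OC(=O)[C@@](C)(O)CO)[C@H]12 | target

## Step count and least certain steps

Total step count: 32. Longest linear sequence: 26 steps (steps 1, 2, 4, 5, 9–26 and 29–32, from 1 to 47).

**Step 22 (key step, proposed new method).**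
- What may go wrong: alkylation through C2 instead of C4; intermolecular alkylation to dimers and oligomers; or opening of the carbanion to a dienyl sulfinate while the SN2 step at the β-branched, β-oxygenated C5 lags behind. The cause is the transannular strain and the entropic cost of a closure that is nine-membered through sulfur and ten-membered through carbon.
- Fallback (known reactions, different ring-closing bond): it sets out from aldehyde 23. Methylenation (Ph3PCH3Br, KN(SiMe3)2) would give the C1 vinyl compound F1. Acetal opening with i-Bu2AlH as in step 18 would give the C5 alcohol F2. Triflation (Tf2O, 2,6-lutidine) and alkylation of sodium trimethyl phosphonoacetate would give the C4 phosphonate F3. A Horner–Wadsworth–Emmons reaction with acrolein (LiCl, DBU) would give the (2E)-2-substituted penta-2,4-dienoate F4, in which the vinyl group is trans to the ester and therefore cis to C5. Ring-closing metathesis between the C1 vinyl group and the diene terminus (second-generation Hoveyda–Grubbs catalyst, high dilution), with loss of ethene, would then form C1=C2 and return to the route at 33. In this fallback the cis geometry of C1=C2 rests on the ring-size preference only and no longer on mechanism.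

**Step 21.**
- What may go wrong: the unstabilised sulfolenyl anion opens to the dienyl sulfinate or is acylated twice, the amide base is consumed by the chloroformate, or deprotonation occurs partly at C1. All of these follow from the short lifetime of this anion on a large substrate.
- Fallback: C15 is brought in on the diene and its oxidation level is adjusted after the cheletropic step, so that no sulfolenyl anion is needed. From 27, cross-metathesis with allyl triethylsilyl ether (second-generation Hoveyda–Grubbs catalyst) would give the (E,E)-dienyl silyl ether F5. Sulfur dioxide 28 would add suprafacially to give the cis-2,5-disubstituted sulfolene F6. PPTS in MeOH would free the primary alcohol F7. Oxidation (TEMPO, PhI(OAc)2, MeCN/H2O) would give the carboxylic acid F8, and Me3SiCHN2 would give 31.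

**Step 9.**
- What may go wrong: proton abstraction at C7 in place of addition, with loss of configuration at C7 or migration of the double bond into conjugation, because C7–H is activated twice.
- Fallback (non-basic acyl substitution): from 8, EtSLi would give the thioester F9. Zinc insertion into 13 (Zn, LiCl, THF) would give the alkylzinc iodide F10. Fukuyama coupling of the two (PdCl2(PPh3)2, toluene) would give 15.

**Step 11.**
- What may go wrong: poor site selectivity (hydrogen abstraction at C7) or over-oxidation to the enal, both inherent in the ene mechanism.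
- Fallback: from 17, epoxidation of the 1,1-disubstituted alkene (mCPBA, NaHCO3) would give the epoxide F11. Base-induced isomerisation of the epoxide with Et2Al(NC9H18) (diethylaluminium 2,2,6,6-tetramethylpiperidide), which removes a proton from the unhindered methyl group, would give the allylic alcohol 18.

**Step 26.**
- What may go wrong: oxidation of, or cycloaddition to, the electron-rich cis,cis-diene by DDQ, or ionisation of the allylic acetate.
- Fallback: the 4-methoxybenzyl group is removed before the diene exists. From 32, DDQ would give the C6 alcohol F12. Thermolysis as in step 23 would give the hydroxy dienoate F13 (or its 6,15-lactone). i-Bu2AlH would reduce either form to the diol F14. Selective acetylation of the primary allylic hydroxyl (AcCl, 2,4,6-collidine, −78 °C) would give 36.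

## Further compounds

F1 | step 22 | C1 vinyl compound from 23 (O5,O6 acetal retained) | COc1ccc(C2OC[C@@H](O2)[C@H](C(=C)CO[Si](c3ccccc3)(c3ccccc3)C(C)(C)C)[C@@H](O[Si](C)(C)C(C)(C)C)C[C@H](C)C=C)cc1
F2 | step 22 | C5 alcohol with O6 4-methoxybenzyl ether and C1 vinyl group | OC[C@@H](OCc1ccc(OC)cc1)[C@H](C(=C)CO[Si](c1ccccc1)(c1ccccc1)C(C)(C)C)[C@@H](O[Si](C)(C)C(C)(C)C)C[C@H](C)C=C
F3 | step 22 | C4 phosphonate: methyl 2-(dimethoxyphosphoryl)alkanoate alkylated at C5 | COC(=O)C(C[C@@H](OCc1ccc(OC)cc1)[C@H](C(=C)CO[Si](c1ccccc1)(c1ccccc1)C(C)(C)C)[C@@H](O[Si](C)(C)C(C)(C)C)C[C@H](C)C=C)P(=O)(OC)OC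
F4 | step 22 | methyl (2E)-2-substituted penta-2,4-dienoate with C1 vinyl group (metathesis substrate) | C=C/C=C(/C(=O)OC)C[C@@H](OCc1ccc(OC)cc1)[C@H](C(=C)CO[Si](c1ccccc1)(c1ccccc1)C(C)(C)C)[C@@H](O[Si](C)(C)C(C)(C)C)C[C@H](C)C=C
F5 | step 21 | (1E,3E)-dienyl triethylsilyl ether with C5 iodide | IC[C@@H](OCc1ccc(OC)cc1)[C@H](C(=C)CO[Si](c1ccccc1)(c1ccccc1)C(C)(C)C)[C@@H](O[Si](C)(C)C(C)(C)C)C[C@H](C)/C=C/C=C/CO[Si](CC)(CC)CC
F6 | step 21 | cis-2,5-disubstituted 3-sulfolene with CH2OSiEt3 on C4 (1R epimer written) | IC[C@@H](OCc1ccc(OC)cc1)[C@H](C(=C)CO[Si](c1ccccc1)(c1ccccc1)C(C)(C)C)[C@@H](O[Si](C)(C)C(C)(C)C)C[C@H](C)[C@@H]1C=C[C@H](CO[Si](CC)(CC)CC)S1(=O)=O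
F7 | step 21 | sulfolene with free C15 alcohol | IC[C@@H](OCc1ccc(OC)cc1)[C@H](C(=C)CO[Si](c1ccccc1)(c1ccccc1)C(C)(C)C)[C@@H](O[Si](C)(C)C(C)(C)C)C[C@H](C)[C@@H]1C=C[C@H](CO)S1(=O)=O
F8 | step 21 | sulfolene C15 carboxylic acid (both C4 epimers) | IC[C@@H](OCc1ccc(OC)cc1)[C@H](C(=C)CO[Si](c1ccccc1)(c1ccccc1)C(C)(C)C)[C@@H](O[Si](C)(C)C(C)(C)C)C[C@H](C)[C@@H]1C=CC(C(=O)O)S1(=O)=O
F9 | step 9 | S-ethyl (2S,3S)-3-hydroxy-4-[(4-methoxybenzyl)oxy]-2-(prop-1-en-2-yl)butanethioate | COc1ccc(COC[C@@H](O)[C@H](C(C)=C)C(=O)SCC)cc1
F10 | step 9 | (R)-{3-[(tert-butyldimethylsilyl)oxy]-2-methylpropyl}zinc iodide | I[Zn]C[C@H](C)CO[Si](C)(C)C(C)(C)C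
F11 | step 11 | epoxide of the 2-propenyl group of 17 (both epimers at the epoxide carbon) | COc1ccc(COC[C@@H](O)[C@H](C2(C)CO2)[C@@H](O)C[C@H](C)CO[Si](C)(C)C(C)(C)C)cc1
F12 | step 26 | C6 alcohol of the bicycle (4-methoxybenzyl group removed from 32) | O=S1(=O)[C@H]2C=C[C@]1(C(=O)OC)C[C@@H](O)[C@H](C(=C)CO[Si](c3ccccc3)(c3ccccc3)C(C)(C)C)[C@@H](O[Si](C)(C)C(C)(C)C)C[C@@H]2C
F13 | step 26 | ring-cis,cis dienoate with free C6 hydroxyl | C[C@@H]1/C=C\C=C(\C(=O)OC)C[C@@H](O)[C@H](C(=C)CO[Si](c2ccccc2)(c2ccccc2)C(C)(C)C)[C@@H](O[Si](C)(C)C(C)(C)C)C1
F14 | step 26 | C6,C15 diol of the ring-cis,cis diene | C[C@@H]1/C=C\C=C(\CO)C[C@@H](O)[C@H](C(=C)CO[Si](c2ccccc2)(c2ccccc2)C(C)(C)C)[C@@H](O[Si](C)(C)C(C)(C)C)C1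
A1 | alternative 1 | acetonide of the target (identical with 46) | C=C1C(=O)O[C@H]2C[C@H](C)/C=C\C=C(\COC(C)=O)C[C@@H](OC(=O)[C@@]3(C)OC(C)(C)OC3)[C@H]12
A2 | alternative 1 | open-chain lactone with Z-alkenyl iodide at C2 and tributylstannyl group at C3 | C=C1C(=O)O[C@@H](C[C@H](C)/C=C\I)[C@@H]1[C@H](OC(=O)[C@@]2(C)OC(C)(C)OC2)C/C(COC(C)=O)=C\[Sn](CCCC)(CCCC)CCCC
A3 | alternative 2 | ten-membered C1,C6-dione with cis C3=C4 (open form of the C8 hemiketal) | O[C@H]1C[C@H](C)C(=O)C/C=C(/CO[Si](C)(C)C(C)(C)C)CC(=O)[C@@H]1CCO[Si](C)(C)C(C)(C)C
A4 | alternative 2 | hexahydronaphthalene with tetrasubstituted C1=C6 alkene | O[C@H]1C[C@H](C)C2=C(CC(CO[Si](C)(C)C(C)(C)C)=CC2)[C@@H]1CCO[Si](C)(C)C(C)(C)C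
A5 | alternative 3 | ten-membered C6 alcohol with the 2-propenyl unit on C7 | C=C(CO[Si](C)(C)C(C)(C)C)[C@@H]1[C@@H](O[Si](C)(C)C(C)(C)C)C[C@H](C)/C=C\C=C(\COCc2ccc(OC)cc2)C[C@H]1O
A6 | alternative 3 | thirteen-membered α-stannyl allyl ether (C6 and C7=C11 descriptors left open) | CCCC[Sn](CCCC)(CCCC)C1OCC(CO[Si](C)(C)C(C)(C)C)=C[C@@H](O[Si](C)(C)C(C)(C)C)C[C@H](C)/C=C\C=C(\COCc2ccc(OC)cc2)C1
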